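Two flasks, one leak.

    X + J ⇌ X.J, settled at all times (K1 = 150 L mol⁻¹, ΔH1 = 12.0 kJ mol⁻¹)
    J → L (k2 = 0.0287 s⁻¹, Ea2 = 84.0 kJ mol⁻¹)
    J + D ⇌ Z + D, rate k3*[D]*[J] forward; the back reaction follows from the equilibrium constant (K3 = 2.3, k3 = 330 L mol⁻¹ s⁻¹, Ea3 = 40.0 kJ mol⁻¹, ΔH3 = −41.0 kJ mol⁻¹)
    Z ⇌ X (k4 = 0.0861 s⁻¹, Ea4 = 93.0 kJ mol⁻¹)
    X ⇌ J (K5 = 0.59, k5 = 0.0185 s⁻¹, Ea5 = 86.0 kJ mol⁻¹, ΔH5 = −27.0 kJ mol⁻¹)
    (constants at 50 °C)

| flask | X | D | temperature | time |
|---|---|---|---|---|
| teal | 0.020 M | 96 µM | 50 °C | 80 s |
| red | 0.020 M | 96 µM | 35 °C | 80 s |

1. the flask that comes out highest in amount of J, in percent of the X charged, or "all alike" when all lie within 1.5 percentage points (teal / red / all alike)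
2. J at the end, in percent of the X charged, teal
3. J at the end, in percent of the X charged, red

- percent here means X units held: one X.J counts as two
- what is said of J includes X.J
- all constants are for 50 °C and move with temperature by the activation energies and enthalpies
- in an amount of J, one X.J counts as one J

We reckon in fractions of the X charged, and we begin with teal as a ring: X, J and Z turn into one another with no exit. D is a catalyst, so its charge times the rate constant of J → Z acts as a pseudo-first-order constant, 0.0317 s⁻¹. Z and X relax by their own step with a half-life of 3.42 s, far shorter than the run, so we treat X and Z as one pool. In teal that pool feeds J at 0.01578 s⁻¹ per unit of pool, and J returns at 0.0630 s⁻¹. The ring therefore balances with 20.0% of the charge as free J.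

Now we open the exit, J → L. Its constant joins the losses of J, so the steady-state share of free J in teal falls to 14.7%, reached with a time constant of 9.30 s. Every unit of L passes through free J, so the pool drains at the exit's constant times that share, 0.004212 s⁻¹: this is the leak constant. We solve both ends and join them. Early on, free J climbs towards its share with the time constant; late on, it decays with the leak. The product gives 10.5% for teal at the end.

Last comes binding. Each X.J holds one X and one J, so it counts two units in the part of the charge outside L, and that balance puts unbound X at 20.4% in teal. X.J counts as one J, so free J is multiplied by 1.61. Teal comes to 16.9%.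

Red runs the same way with its own constants: J → L 0.00627 s⁻¹, X → J 0.00389 s⁻¹, J → Z 0.0153 s⁻¹, and equilibrium constants 0.962 for X ⇌ J, 4.83 for J ⇌ Z and 121 L mol⁻¹ for binding. Its time constant is 34.5 s, longer than teal's. Its share is 11.4% and its leak 7.14 × 10⁻⁴ s⁻¹, slower than teal's. Free J reaches 9.71%, binding with the same balance multiplies it by 1.33, and red comes to 13.0%. Our highest flask is teal.

The forecast also names teal, with 17.5% (16% to 19%) for teal and 12.1% (10.8% to 13.5%) for red. Of red it says: “Most material sits as Z and total J is still rising slowly”. Our figure stands lower than its in teal and higher than its in red.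

The simulation gives 17.3% for teal and 12.2% for red, with teal highest. In teal at 80.0 s, Z is made at 0.0749 of the rate at which it is used up, each step taken net, and free J passes into L at 0.91 of the forward rate into Z. Teal is by then a store emptying through J, which is what the leak of 0.00421 s⁻¹ describes. Read teal at 3.0 min: the leak leaves 46.9% of the pool, the same join gives 6.88% as free J, and the same balance for binding gives 9.85% as J. The computed value is 11.0%.

Its constants were chosen freely; the run is a simulation.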